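A direct plan would C-prenylate and C-geranylate 2,4,6-trihydroxybenzophenone to the diallylated phloroglucinol A1, dearomatise A1 with the enal acetate A2 under a chiral ammonium salt (alkylation–Michael–aldol) to the adamantanol A3, reopen A3 by retro-aldol and turn the freed aldehyde into a prenyl group to reach the diprenyl bicyclic enol A4, close the seven-membered carbocycle of A4 from a C3 radical under oxygen to the peroxy-hemiketal A5 and expand A5 to the 1,2-dioxepane.
Its weakest steps would be three.
(a) The dearomatising alkylation of A1 would have to choose between the geranyl- and the prenyl-bearing ring carbon, which differ only far from the ring, and set the absolute configuration in the same event; a constitutional isomer would be unavoidable.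
(b) The change of the retro-aldol aldehyde of A3 into the prenyl group of A4 (vinyl addition, acetylation, reductive allylic transposition, cross-metathesis) would cost four steps, after a ring closed only to be opened again, for one side chain.
(c) The last step, the radical-chain ring expansion of the peroxy-hemiketal A5, would have no precedent, would leave the peroxy CH centre to conformational preference, and would be run on the final, most precious material.

Locants for all intermediates: ring A = C1 (benzoyl), C2, C3, C4, C5 (geranyl), C9; bridge C6–C7–C8(CH3)2 from C5 to C1; bridge C10–C11 from C7 to C3; C12 = peroxy C(CH3)2 on C11; C13–C14–C15 = CH2, peroxy CH, C(CH3)2OH on C3.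
Cuts: O–C14 (epoxide opened by the C12 peroxide), C1–C8 (cation), C3–C11 (allyl-palladium), C5–C6 (SN2). The ten carbons C6–C7(C8)–C10–C11(C12) are a lavandulyl skeleton and arrive as one achiral diene with two allylic ends.
Ring order: carbocycle C3–C4–C5–C6–C7–C10–C11 first, ring B and with it the cage second, dioxepane last.
Feature behind the key step: C3 is a 2-alkyl-1,3-dione carbon held 1,3 to C5 across the C4 carbonyl, and C11 is the inner terminus of a 2-methylallyl unit whose outer CH2 becomes a methyl group of C12.
Why the weak steps vanish: bromine on C3 leaves only C5 for the dearomatising alkylation; the C7 side chain is part of the chain, and C7 is set by the cage when C8 meets C1; C14 comes from a catalyst-controlled ketone reduction and enters the peroxide through two SN2 inversions.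

Key step: step 11

Remark: bromo ketone 9 is made in step 5 because its supply is uncertain; the cinchonidinium salt (step 8), the Trost ligand (step 11) and RuCl(p-cymene)(TsDPEN) (step 12) are taken in the enantiomeric series expected to give the drawn centres.

Step 1
Reactants: 1 diethyl 2-(propan-2-ylidene)propanedioate
Product: 2 2-(propan-2-ylidene)propane-1,3-diol
Conditions: i-Bu2AlH (4.5 equiv), CH2Cl2, −78 → 0 °C; aq. potassium sodium tartrate
Reagents that add atoms: none
Why: Exhaustive 1,2-reduction of both esters of an alkylidene malonate should give the bis-allylic diol without conjugate reduction (ester reduction).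

Step 2
Reactants: 2 2-(propan-2-ylidene)propane-1,3-diol
Product: 3 1-bromo-2-(bromomethyl)-3-methylbut-2-ene
Conditions: PBr3 (0.8 equiv), Et2O, −10 → 0 °C
Reagents that add atoms: phosphorus tribromide, BrP(Br)Br
Why: Both primary allylic alcohols are exchanged for bromide, and the primary dibromide with the tetrasubstituted alkene is the stable allylic isomer (bromination of allylic alcohols).

Step 3
Reactants: 4 prop-2-yn-1-ol; 3 1-bromo-2-(bromomethyl)-3-methylbut-2-ene
Product: 6 (2E)-5-(bromomethyl)-2,6-dimethylhepta-2,5-dien-1-ol, via alkenylalane 5 (not isolated)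
Conditions: Me3Al (3 equiv), Cp2ZrCl2 (25 mol %), ClCH2CH2Cl, 0 → 23 °C; then 3 (3 equiv), Pd(PPh3)4 (3 mol %), THF, 23 °C; aq. NH4Cl
Reagents that add atoms: trimethylaluminium, C[Al](C)C
Why: Negishi carboalumination adds methyl and aluminium syn and so fixes the E alkene, and the alkenylalane is coupled under zerovalent palladium with one of the two equivalent allylic bromides of 3 (taken in excess) at its CH2 end (alkenyl–allyl cross-coupling).

Step 4
Reactants: 6 (2E)-5-(bromomethyl)-2,6-dimethylhepta-2,5-dien-1-ol
Product: 7 (2E)-5-(bromomethyl)-2,6-dimethylhepta-2,5-dien-1-yl methyl carbonate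
Conditions: ClCO2Me (1.2 equiv), pyridine (1.5 equiv), CH2Cl2, −20 → 0 °C
Reagents that add atoms: methyl chloroformate, COC(=O)Cl
Why: O-Acylation turns the primary allylic alcohol into the carbonate that zerovalent palladium will ionise later, while the allylic bromide is kept for the SN2 step (carbonate formation).

Step 5
Reactants: 8 3-hydroxy-3-methylbutan-2-one
Product: 9 1-bromo-3-hydroxy-3-methylbutan-2-one
Conditions: Br2 (1.0 equiv), MeOH, 0 → 23 °C
Reagents that add atoms: bromine, BrBr
Why: Bromination can only take the methyl group, since the other α-carbon is quaternary (ketone α-halogenation).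

Step 6
Reactants: 10 (2,4,6-trihydroxyphenyl)(phenyl)methanone
Product: 11 (3-bromo-2,4,6-trihydroxyphenyl)(phenyl)methanone
Conditions: N-bromosuccinimide (1.0 equiv), THF, −78 → −40 °C
Reagents that add atoms: N-bromosuccinimide, O=C1CCC(=O)N1Br
Why: One of the two equivalent free ring positions is brominated, and the first bromine slows a second substitution (electrophilic aromatic substitution); this bromine will block C3.

Step 7
Reactants: 11 (3-bromo-2,4,6-trihydroxyphenyl)(phenyl)methanone; 12 (2E)-1-bromo-3,7-dimethylocta-2,6-diene (geranyl bromide)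
Product: 13 {3-bromo-5-[(2E)-3,7-dimethylocta-2,6-dien-1-yl]-2,4,6-trihydroxyphenyl}(phenyl)methanone
Conditions: KOH (10 % aq.), 0 °C
Reagents that add atoms: none
Why: C-Alkylation of the phenoxide in water should take the one remaining ring C–H and keep the E geometry (C-geranylation, SN2).

Step 8
Reactants: 13 {3-bromo-5-[(2E)-3,7-dimethylocta-2,6-dien-1-yl]-2,4,6-trihydroxyphenyl}(phenyl)methanone; 7 (2E)-5-(bromomethyl)-2,6-dimethylhepta-2,5-dien-1-yl methyl carbonate
Product: 14 (6S)-2-benzoyl-4-bromo-6-[(2E)-3,7-dimethylocta-2,6-dien-1-yl]-3,5-dihydroxy-6-[(4E)-6-(methoxycarbonyloxy)-5-methyl-2-(propan-2-ylidene)hex-4-en-1-yl]cyclohexa-2,4-dien-1-one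
Conditions: O-allyl-N-(9-anthracenylmethyl)cinchonidinium bromide (20 mol %), CsOH·H2O, CH2Cl2, 4 Å molecular sieves, −50 → −30 °C
Reagents that add atoms: none
Why: Alkylative dearomatisation under phase-transfer catalysis: with C3 occupied by bromine only the geranyl-bearing C5 can take the primary allylic bromide at carbon (SN2), and the chiral ion pair selects the face, which should set C5 as (S).

Step 9
Reactants: 14 (6S)-bromo dienone as named in step 8
Product: 15 (6S)-2-benzoyl-6-[(2E)-3,7-dimethylocta-2,6-dien-1-yl]-3,5-dihydroxy-6-[(4E)-6-(methoxycarbonyloxy)-5-methyl-2-(propan-2-ylidene)hex-4-en-1-yl]cyclohexa-2,4-dien-1-one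
Conditions: Na2SO3 (1.5 equiv, aq.), THF, 0 °C
Reagents that add atoms: none
Why: The bromine of a 2-bromo-1,3-dione is a positive halogen and is removed by sulfite without touching alkenes, carbonate or C5 (reductive dehalogenation).

Step 10
Reactants: 15 (6S)-dienone as named in step 9; 9 1-bromo-3-hydroxy-3-methylbutan-2-one
Product: 16 (6S)-2-benzoyl-6-[(2E)-3,7-dimethylocta-2,6-dien-1-yl]-3,5-dihydroxy-4-(3-hydroxy-3-methyl-2-oxobutyl)-6-[(4E)-6-(methoxycarbonyloxy)-5-methyl-2-(propan-2-ylidene)hex-4-en-1-yl]cyclohexa-2,4-dien-1-one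
Conditions: K2CO3 (1.2 equiv), acetone, 0 → 23 °C
Reagents that add atoms: none
Why: The only enolic C–H, C3, is alkylated at carbon by the α-bromo ketone, a very reactive SN2 partner for 1,3-dione enolates, and carbonate is too weak a base to ionise the tertiary alcohol (C-alkylation of a cyclic 1,3-dione).

Step 11
Reactants: 16 (6S)-trione as named in step 10
Product: 17 (3S,5S,11R)-bridged bicyclo[4.3.1]decane trione: C3–C11 bond closed, ring C3–C4–C5–C6–C7–C10–C11 across ring A, C7 isopropylidene, C11 prop-1-en-2-yl on the C4 side, C3 side chain CH2C(=O)C(CH3)2OH anti to the bridge, C1 benzoyl enol, C5 geranyl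
Conditions: Pd2(dba)3·CHCl3 (2.5 mol %), (R,R)-DACH-phenyl Trost ligand (7.5 mol %), CH2Cl2, 0 → 23 °C
Reagents that add atoms: none
Why: Zerovalent palladium ionises the primary allylic carbonate (CO2 and methoxide leave, methoxide deprotonates the 2-alkyl-1,3-dione), and C3 attacks the inner terminus C11 of the tethered 2-methylallyl-palladium unit anti to the metal. The closest known reactions are the ring-forming Tsuji–Trost alkylation of 2-substituted 1,3-diketones and the dearomative conjunctive allylic annulations of acylphloroglucinols. The cycloheptane closes in the exo mode on the allyl unit (seven-membered ring, alkene left outside), since attack at the CH2 end would need a nine-membered ring with an E alkene. C3 is fixed by the tether, because the four-atom bridge can reach C3 only on the face of C5 that carries C6, so C11 ends cis to C6 and the keto side chain anti; C11 is set by the face of the allyl unit that is attacked, the two faces exchange through the η1 form at the CH2 end, and the ligand is expected to select the isomer with the allyl unit over the C4 carbonyl, away from the benzoyl side. The step needs C3 to react in preference to the benzoyl-bearing C1 and to oxygen, which the much lower nucleophilicity of the triketone carbon and the reversibility of O-allylation under zerovalent palladium should secure. The allyl groups on the quaternary C5 must not ionise, hence the low temperature.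

Step 12
Reactants: 17 bridged trione as named in step 11
Product: 18 (3S,5S,11R,14S)-diol: 17 with the side-chain ketone reduced, C3 side chain CH2–CH(OH)–C(CH3)2OH
Conditions: RuCl(p-cymene)(TsDPEN) (2 mol %, enantiomer giving (14S)-18), HCO2H–Et3N (5:2), 23 °C
Reagents that add atoms: none
Why: Noyori–Ikariya transfer hydrogenation should reduce only the α-hydroxy ketone of the side chain (the ring carbonyls are enolised or flanked by quaternary carbons, the alkenes are inert), and the catalyst distinguishes the C(CH3)2OH side from the CH2 side, with the face chosen by the catalyst enantiomer to give the (S) carbinol C14.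

Step 13
Reactants: 18 diol as named in step 12
Product: 19 (3S,5S,11S,14S)-C12 triethylsilyl peroxide: 18 with C11 bearing C(CH3)2–O–O–SiEt3 in place of prop-1-en-2-yl
Conditions: Co(thd)2 (5 mol %), O2 (1 atm), Et3SiH (2 equiv), ClCH2CH2Cl, 23 °C
Reagents that add atoms: dioxygen, O=O; triethylsilane, CC[SiH](CC)CC
Why: Isayama–Mukaiyama hydroperoxidation: hydrogen-atom transfer from the hydride formed from Co(thd)2 and Et3SiH to the 1,1-disubstituted alkene gives the tertiary C12 radical, which takes up O2 and is silylated, while the tetrasubstituted and trisubstituted alkenes react far more slowly and no stereocentre is formed.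

Step 14
Reactants: 19 silyl peroxide as named in step 13
Product: 20 cage diol peroxy-hemiketal: C1–C8 bond closed (ring B and homoadamantane cage, C7–H outward, ring centres as in the target), C12 hydroperoxide closed on the C4 carbonyl as a 1,2-dioxan-3-ol, C3 side chain CH2–CH(OH)–C(CH3)2OH with (14S)
Conditions: (1S)-camphor-10-sulfonic acid (20 mol %), (CF3)2CHOH–CH2Cl2 (1:1), −20 → 23 °C; aq. NaHCO3
Reagents that add atoms: none
Why: Cation–olefin cyclisation ended by the enol carbon of the 2-acyl-1,3-dione, the reaction type of the biomimetic bicyclo[3.3.1] closures of dearomatised acylphloroglucinols: reversible protonation of the isopropylidene group gives the C8 cation, which C1 can reach only when the proton sits on the outer face of C7, so that C7 and C1 are set by the cage while the other C7 epimer and any O-alkylated enol ether return through the cation; the acid also removes the silyl group, and the hydroperoxide rests on the C4 ketone in the only configuration the ring fusion allows.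

Step 15
Reactants: 20 cage diol peroxy-hemiketal as named in step 14
Product: 23 CNP0148771.1, via mesylate 21 (not isolated), via epoxy hydroperoxide 22 (not isolated)
Conditions: MsCl (1.3 equiv), Et3N (2 equiv), CH2Cl2, −30 °C; then Cs2CO3 (3 equiv), MeCN, 0 → 23 °C
Reagents that add atoms: none
Why: Sulfonylation takes the only secondary hydroxyl (the hydroperoxide is masked as the tertiary hemiketal), carbonate then closes the epoxide from the tertiary alkoxide with inversion at C14 and frees the peroxide anion from the hemiketal, which opens the epoxide 7-exo-tet at C14 with a second inversion (intramolecular epoxide opening by a hydroperoxide), so that C14 keeps the (S) arrangement of step 12.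

**Compound list**

1 | diethyl 2-(propan-2-ylidene)propanedioate | CCOC(=O)C(C(=O)OCC)=C(C)C | starting material
2 | 2-(propan-2-ylidene)propane-1,3-diol | OCC(CO)=C(C)C | intermediate
3 | 1-bromo-2-(bromomethyl)-3-methylbut-2-ene | BrCC(CBr)=C(C)C | intermediate
4 | prop-2-yn-1-ol | C#CCO | starting material
5 | dimethylaluminium (2E)-3-(dimethylalumanyl)-2-methylprop-2-en-1-olate (not isolated) | C[Al](C)OC/C(C)=C/[Al](C)C | intermediate
6 | (2E)-5-(bromomethyl)-2,6-dimethylhepta-2,5-dien-1-ol | OC/C(C)=C/CC(CBr)=C(C)C | intermediate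
7 | (2E)-5-(bromomethyl)-2,6-dimethylhepta-2,5-dien-1-yl methyl carbonate | COC(=O)OC/C(C)=C/CC(CBr)=C(C)C | intermediate
8 | 3-hydroxy-3-methylbutan-2-one | CC(=O)C(C)(C)O | starting material
9 | 1-bromo-3-hydroxy-3-methylbutan-2-one | OC(C)(C)C(=O)CBr | intermediate
10 | (2,4,6-trihydroxyphenyl)(phenyl)methanone | O=C(c1ccccc1)c1c(O)cc(O)cc1O | starting material
11 | (3-bromo-2,4,6-trihydroxyphenyl)(phenyl)methanone | O=C(c1ccccc1)c1c(O)cc(O)c(Br)c1O | intermediate
12 | (2E)-1-bromo-3,7-dimethylocta-2,6-diene (geranyl bromide) | CC(C)=CCC/C(C)=C/CBr | starting material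
13 | {3-bromo-5-[(2E)-3,7-dimethylocta-2,6-dien-1-yl]-2,4,6-trihydroxyphenyl}(phenyl)methanone | O=C(c1ccccc1)c1c(O)c(Br)c(O)c(C/C=C(\C)CCC=C(C)C)c1O | intermediate
14 | (6S)-2-benzoyl-4-bromo-6-geranyl-3,5-dihydroxy-6-[(4E)-6-(methoxycarbonyloxy)-5-methyl-2-(propan-2-ylidene)hex-4-en-1-yl]cyclohexa-2,4-dien-1-one | CC(C)=CCC/C(C)=C/C[C@@]1(CC(=C(C)C)C/C=C(C)/COC(=O)OC)C(=O)C(C(=O)c2ccccc2)=C(O)C(Br)=C1O | intermediate
15 | (6S)-2-benzoyl-6-geranyl-3,5-dihydroxy-6-[(4E)-6-(methoxycarbonyloxy)-5-methyl-2-(propan-2-ylidene)hex-4-en-1-yl]cyclohexa-2,4-dien-1-one | CC(C)=CCC/C(C)=C/C[C@@]1(CC(=C(C)C)C/C=C(C)/COC(=O)OC)C(=O)C(C(=O)c2ccccc2)=C(O)C=C1O | intermediate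
16 | (6S)-2-benzoyl-6-geranyl-3,5-dihydroxy-4-(3-hydroxy-3-methyl-2-oxobutyl)-6-[(4E)-6-(methoxycarbonyloxy)-5-methyl-2-(propan-2-ylidene)hex-4-en-1-yl]cyclohexa-2,4-dien-1-one | CC(C)=CCC/C(C)=C/C[C@@]1(CC(=C(C)C)C/C=C(C)/COC(=O)OC)C(=O)C(C(=O)c2ccccc2)=C(O)C(CC(=O)C(C)(C)O)=C1O | intermediate
17 | (3S,5S,11R)-bridged bicyclo[4.3.1]decane trione: C3–C11 closed, C7 isopropylidene, C11 prop-1-en-2-yl, C3 CH2C(=O)C(CH3)2OH, C1 benzoyl enol, C5 geranyl | CC(C)=CCC/C(C)=C/C[C@]12CC(=C(C)C)C[C@H](C(C)=C)[C@](CC(=O)C(C)(C)O)(C1=O)C(O)=C(C(=O)c1ccccc1)C2=O | intermediate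
18 | (3S,5S,11R,14S)-diol: 17 with C3 side chain CH2–CH(OH)–C(CH3)2OH | CC(C)=CCC/C(C)=C/C[C@]12CC(=C(C)C)C[C@H](C(C)=C)[C@](C[C@H](O)C(C)(C)O)(C1=O)C(O)=C(C(=O)c1ccccc1)C2=O | intermediate
19 | (3S,5S,11S,14S)-C12 triethylsilyl peroxide of 18 | CC(C)=CCC/C(C)=C/C[C@]12CC(=C(C)C)C[C@H](C(C)(C)OO[Si](CC)(CC)CC)[C@](C[C@H](O)C(C)(C)O)(C1=O)C(O)=C(C(=O)c1ccccc1)C2=O | intermediate
20 | cage diol peroxy-hemiketal: homoadamantane trione core, C12–O–O closed on C4 as 1,2-dioxan-3-ol, C3 side chain (14S)-CH2–CH(OH)–C(CH3)2OH | CC(C)=CCC/C(C)=C/C[C@]12C[C@@H]3C[C@@H]4C(C)(C)OO[C@@]1(O)[C@]4(C[C@H](O)C(C)(C)O)C(=O)[C@](C(=O)c5ccccc5)(C2=O)C3(C)C | intermediate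
21 | (14S)-C14 methanesulfonate of 20 (not isolated) | CC(C)=CCC/C(C)=C/C[C@]12C[C@@H]3C[C@@H]4C(C)(C)OO[C@@]1(O)[C@]4(C[C@H](OS(C)(=O)=O)C(C)(C)O)C(=O)[C@](C(=O)c5ccccc5)(C2=O)C3(C)C | intermediate
22 | epoxy hydroperoxide: cage trione with free C12 hydroperoxide and (14R)-(3,3-dimethyloxiran-2-yl)methyl on C3 (not isolated) | CC(C)=CCC/C(C)=C/C[C@]12C[C@@H]3C[C@H](C(C)(C)OO)[C@](C[C@H]4OC4(C)C)(C1=O)C(=O)[C@](C(=O)c4ccccc4)(C2=O)C3(C)C | intermediate
23 | CNP0148771.1 | CC(C)=CCC/C(C)=C/C[C@]12C[C@@H]3C[C@@H]4C(C)(C)OO[C@H](C(C)(C)O)C[C@@]4(C1=O)C(=O)[C@](C(=O)c1ccccc1)(C2=O)C3(C)C | target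

Total steps: 15. Longest linear sequence: 12 (steps 1–4, then 8–15).

Steps most likely to fail:

Step 14. The C8 cation may be captured by the enol oxygen on C9 instead of by C1, the acid may protonate the geranyl alkenes, or it may ionise the tertiary alcohol or the peroxide before the cage closes. The fallback sets out from 19: protonation with pyridinium p-toluenesulfonate in CH2Cl2, which should spare the silyl peroxide, would give the cyclic enol ether F1. F1 would then be taken through a Lewis-acid-induced 1,3 shift of C8 from oxygen to C1 (BF3·OEt2, CH2Cl2, −40 °C), the ion pair collapsing at carbon in the non-protic medium. Aqueous work-up removes the silyl group and the route is rejoined at 20.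

Step 11. Closure at the fully substituted C3 may be slow, so that attack at the CH2 end of the allyl unit, O-allylation or ionisation of the allyl groups on C5 takes over, and the face selection at C11 may be poor. The fallback reverses the order of the two C3 alkylations. It sets out from 15, whose unsubstituted C3 would be closed onto C11 under the same type of catalysis to give the bridged trione F2. The tertiary C3 of F2 would then be C-alkylated with 9 (K2CO3, acetone), which can enter only anti to the bridge, and the route is rejoined at 17.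

Step 15. Hydroperoxide in equilibrium with the hemiketal may be sulfonylated, the peroxide anion may displace the mesylate directly (wrong C14 epimer), or the base may cleave the secondary peroxide (Kornblum–DeLaMare). The fallback installs the leaving group before any peroxide exists. It sets out from 18: MsCl (2.2 equiv) and Et3N, then brief methanolysis of the enol sulfonate, would give the mesylate F3. Isayama–Mukaiyama peroxidation of F3 would give the silyl peroxide F4, and the acid of step 14 would convert F4 into 21, where the route is rejoined for the carbonate treatment.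

Further compounds
F1 | step 14 | cyclic enol ether: C8 bonded to the oxygen on C9 (tetrahydropyran ring O–C8–C7–C6–C5–C9 fused to ring A), C12 silyl peroxide and diol side chain kept, C7 either epimer | CC(C)=CCC/C(C)=C/C[C@]12CC3C[C@H](C(C)(C)OO[Si](CC)(CC)CC)[C@](C[C@H](O)C(C)(C)O)(C1=O)C(=O)C(C(=O)c1ccccc1)=C2OC3(C)C
F2 | step 11 | bridged bicyclo[4.3.1]decane trione with C3–H: C3–C11 closed, C7 isopropylidene, C11 prop-1-en-2-yl | CC(C)=CCC/C(C)=C/C[C@]12CC(=C(C)C)C[C@H](C(C)=C)[C@H](C1=O)C(O)=C(C(=O)c1ccccc1)C2=O
F3 | step 15 | (14S)-C14 methanesulfonate of 18 | CC(C)=CCC/C(C)=C/C[C@]12CC(=C(C)C)C[C@H](C(C)=C)[C@](C[C@H](OS(C)(=O)=O)C(C)(C)O)(C1=O)C(O)=C(C(=O)c1ccccc1)C2=O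
F4 | step 15 | C12 triethylsilyl peroxide of F3 | CC(C)=CCC/C(C)=C/C[C@]12CC(=C(C)C)C[C@H](C(C)(C)OO[Si](CC)(CC)CC)[C@](C[C@H](OS(C)(=O)=O)C(C)(C)O)(C1=O)C(O)=C(C(=O)c1ccccc1)C2=O
A1 | direct plan | 3-geranyl-5-prenyl-2,4,6-trihydroxybenzophenone | O=C(c1ccccc1)c1c(O)c(C/C=C(\C)CCC=C(C)C)c(O)c(CC=C(C)C)c1O
A2 | direct plan | (2-formyl-3-methylbut-2-en-1-yl) acetate | CC(=O)OCC(C=O)=C(C)C
A3 | direct plan | adamantanol from alkylation–Michael–aldol, mixture of carbinol epimers | CC(C)=CCC/C(C)=C/C[C@]12C[C@@H]3C(O)[C@](CC=C(C)C)(C1=O)C(=O)[C@](C(=O)c4ccccc4)(C2=O)C3(C)C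
A4 | direct plan | 1-benzoyl-5-geranyl-4-hydroxy-8,8-dimethyl-3,7-endo-diprenylbicyclo[3.3.1]non-3-ene-2,9-dione | CC(C)=CCC/C(C)=C/C[C@]12C[C@H](CC=C(C)C)C(C)(C)[C@@](C(=O)c3ccccc3)(C2=O)C(=O)C(CC=C(C)C)=C1O
A5 | direct plan | homoadamantane 1,2-dioxan-3-ol with C3 prenyl | CC(C)=CCC/C(C)=C/C[C@]12C[C@@H]3C[C@@H]4C(C)(C)OO[C@@]1(O)[C@]4(CC=C(C)C)C(=O)[C@](C(=O)c5ccccc5)(C2=O)C3(C)C
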